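**Remark on the chemistry.** The target has no stereocentre. The only stereochemical element in the route is the (E) double bond of 7, 8 and 9, which the last step removes. Short-lived ions (the cinnamyl cation of step 4, metal alkoxides) are not counted as compounds.

## Structural features

- Compound 10 is an achiral benzophenone. Ring A (C1 bonded to the ketone carbon, C2 OH, C4 OMe, C5 alkyl) and ring B (a 4-hydroxyphenyl group) are joined through the carbonyl carbon.
- C5 of ring A carries a saturated three-carbon chain (Cα, Cβ, Cγ) that ends in ring C, a second 4-hydroxyphenyl group.
- There are no rings beyond the three benzene rings and no stereocentres, so every problem is one of position and functional-group compatibility.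
- Ring A is 1,2,4,5-tetrasubstituted. Its C2 hydroxyl is hydrogen-bonded to the ketone, and C3 and C6 remain CH.
- The sensitive points are the three phenolic oxygens, of which only the one at C4 is methylated, and the diaryl ketone, a doubly benzylic carbonyl open to over-reduction. In the intermediates an electron-rich styrene is acid-sensitive as well.
- The real difficulty is regiochemical: the aroyl group must sit ortho to the free hydroxyl and para to the methoxyl, and the chain para to the hydroxyl and ortho to the methoxyl, without a sequence of protecting-group steps.
- The key step exploits C5. It is para to the C2 hydroxyl, ortho to the C4 methoxyl, meta to the ketone and next to an unsubstituted carbon (C6), and the group it bears is an aryl–C3 (C6–C3) unit with the skeleton of a cinnamyl group. The C5–Cα bond can therefore be made by Friedel–Crafts cinnamylation, and the Cβ=Cγ double bond removed afterwards.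

## Logic of the disconnections

**10 back to 9.** No skeletal bond is cut. The Cβ–Cγ single bond becomes an (E) double bond and the O–H of ring C becomes an O–benzyl bond. This makes the C5–Cα bond recognisable as one formed by an allylic cation, and the para oxygen, kept as an ether, stabilises that cation. Nothing is lost in simplicity, because one operation removes both the unsaturation and the benzyl group. The forward step must saturate C=C and cleave the benzylic C–O bond while leaving the diaryl C=O bond intact.

**9 back to 4 and 8.** The bond cut is C5–Cα. C5 is the most electron-rich unhindered carbon of 9, and Cα is the terminus of a cinnamyl cation available from an allylic alcohol. The cut divides 9 into two pieces of similar size (fourteen and sixteen carbons) and needs no protecting group on 4. The forward step must select C5 over C3, ring B and the oxygens, give the linear isomer, stop after one alkylation, and beat self-condensation of 8.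

**4 back to 1 and 2 (through 3).** The bond cut joins C1 of ring A to the carbonyl carbon. The acyl group lies ortho to the hydroxyl and para to the methoxyl of 1, the position favoured when a boron chelate such as 3 can form. Both pieces are commercial. The forward acylation must go ortho, not para, to the hydroxyl of 1, and must leave the methyl ether and the free phenol of 2 unchanged.

**8 back to 7, then 5 and 6.** First the CH2–OH group is traced to an ester (a change of oxidation level only). Then the Cβ=Cγ double bond of 7 is cut. This leads to a commercial aldehyde, 5, and a commercial phosphonate, 6, which supplies Cα and Cβ. The forward olefination must give the (E) alkene, and the reduction must be 1,2-selective.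

## Other disconnections considered

**Alternative 1: ring A by Claisen–aldol assembly.**
- **Cut:** through ring A at C3–C4 and C1–C6, so the ring is assembled from two three-carbon pieces in the manner of a polyketide.
- **Forward key step:** the dianion of 1-[4-(benzyloxy)phenyl]butane-1,3-dione A2 would be acylated at its methyl terminus by methyl 5-[4-(benzyloxy)phenyl]-2-(dimethoxymethyl)pentanoate A3 (C3–C4). Acid would then unmask the acetal carbon as an oxocarbenium ion that the enolised C1 attacks (C1–C6). Loss of methanol and enolisation would give [4-(benzyloxy)phenyl](5-{3-[4-(benzyloxy)phenyl]propyl}-2,4-dihydroxyphenyl)methanone A1.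
- **In favour:** the aroyl group and the chain are placed by connectivity, not by directing effects, so C3-versus-C5 selectivity, over-alkylation and attack on ring B cannot arise. The chain arrives saturated.
- **Against:** A1 has both the C2 and C4 oxygens free, so a selective O-methylation at C4 must follow (plausible, since the C2 hydroxyl is chelated, but an extra step). A3 is an α-branched ester with an acidic α-hydrogen, so proton transfer to the dianion would compete with acylation. The triketone could close through oxygen to a 4-pyranone instead of through carbon. A3 also needs its own multi-step preparation.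
- **Comparison:** on structure this alternative is the better plan, because it removes the regiochemical question on which step 4 rests. On the final deprotection it is the equal of the chosen plan (one hydrogenolysis over Pd/C beside the same ketone). On mechanism it links several carbonyl condensations, each with a competing channel, where the chosen plan needs one electrophilic substitution. On step economy it would take about nine operations and two benzyl groups against five operations and one.

**Alternative 2: ring B by chromone ring transformation.**
- **Cut:** ring B is taken apart at the bond from the carbon ortho to the ketone to its neighbour and at the bond from the ester-bearing carbon to the former formyl carbon. The C2 oxygen of ring A is tied into a pyranone.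
- **Forward key step:** 6-{3-[4-(benzyloxy)phenyl]propyl}-7-methoxy-4-oxo-4H-chromene-3-carbaldehyde A5 would react with 1-methoxy-1,3-bis(trimethylsilyloxy)buta-1,3-diene A6 under silyl triflate catalysis. The diene terminus adds to chromone C2, the pyranone opens to release the ring A phenol, and the central diene carbon condenses with the formyl group. The product would be methyl 5-(5-{3-[4-(benzyloxy)phenyl]propyl}-2-hydroxy-4-methoxybenzoyl)-2-hydroxybenzoate A4.
- **In favour:** the diaryl ketone is formed without a Friedel–Crafts acylation, the C2 hydroxyl is released by the mechanism, and the C4 methyl ether is present from the start. On this point it is better than step 1 of the chosen plan, whose regiochemistry depends on chelation.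
- **Against:** A4 carries a methoxycarbonyl group the target lacks, so saponification and a forcing decarboxylation of a salicylic acid would have to follow. A5 derives from 1-(5-{3-[4-(benzyloxy)phenyl]propyl}-2-hydroxy-4-methoxyphenyl)ethan-1-one A7, which already bears the C5 chain, so the central problem of attaching the C6–C3 unit is moved to an earlier compound, not solved.
- **Comparison:** on structure it spends its key step on ring B, which the chosen plan obtains ready-made in 2. It is the equal of the chosen plan in still needing a substitution or coupling at C5, and arguably better in that this would be done on a substrate with no competing ring B. On mechanism the domino sequence is electronically well matched. On step economy it is clearly longer, about ten operations with one harsh decarboxylation.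

**Alternative 3: ring A from a 2-pyrone and an ynol ether.**
- **Cut:** ring A at C3–C4 and C5–C6, which splits it into a four-carbon diene (C1, C2, C3, C6) and a two-carbon alkyne (C4, C5).
- **Forward key step:** 4-(benzyloxy)-5-[4-(benzyloxy)benzoyl]-2H-pyran-2-one A9 would add 1-(benzyloxy)-4-(5-methoxypent-4-yn-1-yl)benzene A10 across pyrone C3 and C6 in a Diels–Alder reaction. The bridged lactone would aromatise by decarboxylation to [2-(benzyloxy)-5-{3-[4-(benzyloxy)phenyl]propyl}-4-methoxyphenyl][4-(benzyloxy)phenyl]methanone A8.
- **In favour:** all four substituents of ring A are set in one step. The polarisation is matched: the chain-bearing alkyne carbon, the nucleophilic end of the ynol ether, should bond to pyrone C6, the end activated by the aroyl group. The three oxygens are differentiated from the outset, and a methyl ynol ether has no β-hydrogen for thermal loss to a ketene.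
- **Against:** neither partner is simple. A10 is hydrolytically labile and needs several steps from the parent alkyne. A9 has its acyl group at C5, whereas direct acylation of a 4-hydroxy-2-pyrone would go to C3, so it must be built from acyclic precursors. The donor at C4 makes the pyrone a poorer diene, so heating would be needed.
- **Comparison:** on structure it is better, because the substitution pattern follows from connectivity. After the key step it is the equal of the chosen plan (a single hydrogenolysis), and better in that no alkene must be reduced beside the ketone. On mechanism it is a pericyclic cascade whose regiochemistry rests on a polar argument, as the site selectivity of step 4 does. On step economy it would run to well over ten operations and three benzyl groups, against five and one.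

Key step: step 4

## Route

Step 1
Reactants: 1 3-methoxyphenol; 2 4-hydroxybenzoic acid
Product: 4 (2-hydroxy-4-methoxyphenyl)(4-hydroxyphenyl)methanone, via difluoroboron chelate of the ketone 3 (not isolated)
Conditions: BF3·OEt2 (neat, excess), 90 °C; then MeOH/H2O, 60 °C
Reagents that add atoms: none
Why: BF3-promoted Friedel–Crafts acylation of a phenol by a free carboxylic acid (possibly through the aryl ester and a Fries-type shift). The acyl group should enter C6 of 1, ortho to the hydroxyl and para to the methoxyl, because only that product closes the six-membered O–BF2–O chelate 3, which also shields the new ketone. The ring of 2 is deactivated by its carboxyl group and should not acylate itself, and warm aqueous methanol hydrolyses 3 to 4.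

Step 2
Reactants: 5 4-(benzyloxy)benzaldehyde; 6 triethyl phosphonoacetate
Product: 7 ethyl (2E)-3-[4-(benzyloxy)phenyl]prop-2-enoate
Conditions: NaH, THF, 0 °C to rt
Reagents that add atoms: none
Why: Horner–Wadsworth–Emmons olefination. The stabilised phosphonate anion adds reversibly to the non-enolisable aldehyde and collapses through the less crowded oxaphosphetane, which should give the (E) ester; the benzyl ether is inert to NaH.

Step 3
Reactants: 7 ethyl (2E)-3-[4-(benzyloxy)phenyl]prop-2-enoate
Product: 8 (2E)-3-[4-(benzyloxy)phenyl]prop-2-en-1-ol
Conditions: i-Bu2AlH (2.5 equiv), CH2Cl2, −78 to 0 °C; aq. KNaC4H4O6 (potassium sodium tartrate)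
Reagents that add atoms: none
Why: 1,2-Reduction of an α,β-unsaturated ester to the allylic alcohol by i-Bu2AlH. The electrophilic aluminium hydride delivers hydride to the carbonyl carbon only, so the conjugated double bond and the benzyl ether should be untouched and the (E) geometry kept.

Step 4
Reactants: 4 (2-hydroxy-4-methoxyphenyl)(4-hydroxyphenyl)methanone; 8 (2E)-3-[4-(benzyloxy)phenyl]prop-2-en-1-ol
Product: 9 (5-{(2E)-3-[4-(benzyloxy)phenyl]prop-2-en-1-yl}-2-hydroxy-4-methoxyphenyl)(4-hydroxyphenyl)methanone
Conditions: Sc(OTf)3 (5 mol %), MeNO2, 25–40 °C; 8 added slowly to 4 (2 equiv)
Reagents that add atoms: none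
Why: Sc(OTf)3, or the triflic acid it releases, ionises the allylic C–O bond of 8 to the 4-benzyloxycinnamyl cation, whose charge is shared by Cα, Cγ and the para oxygen and which is the laboratory counterpart of a quinone-methide-type biosynthetic electrophile. C5 of 4 attacks Cα and the arenium ion loses a proton, so the one new bond is C5–Cα; the closest known reaction type is the acid-catalysed Friedel–Crafts allylation of resorcinol-type phenols by cinnamyl alcohols. No ring is closed and no stereocentre is made, and the (E) geometry follows from the transoid cation and from thermodynamic control. The step needs site selectivity, and C5 is the only carbon that receives donation from both the para C2 hydroxyl and the ortho C4 methoxyl while being meta to the ketone and having an unsubstituted neighbour; C3 has the same donors but is wedged between two oxygens, and the ring B carbons ortho to the C4' hydroxyl have a single donor, so the discrimination is a count of donors and not simply deactivation of ring B by its carbonyl, which ring A shares. O-Cinnamyl ethers should re-ionise under the conditions, and attack through Cγ would give a crowded 1,1-diarylpropene that gives up the styrene conjugation, so material should collect in linear 9. Because the new chain lies ortho to a methoxyl and not to a hydroxyl, the acid-catalysed chroman closure typical of ortho-cinnamylphenols cannot occur. An excess of 4 (recoverable) and slow addition of 8 keep the cation concentration low, which should suppress a second alkylation at C3 and self-condensation of 8.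

Step 5
Reactants: 9 (5-{(2E)-3-[4-(benzyloxy)phenyl]prop-2-en-1-yl}-2-hydroxy-4-methoxyphenyl)(4-hydroxyphenyl)methanone
Product: 10 {2-hydroxy-5-[3-(4-hydroxyphenyl)propyl]-4-methoxyphenyl}(4-hydroxyphenyl)methanone
Conditions: H2 (1 atm), 10% Pd/C, EtOAc/EtOH, rt; stopped after uptake of 2 equiv H2
Reagents that add atoms: none
Why: Heterogeneous catalytic hydrogenation of a 1,2-disubstituted alkene combined with hydrogenolysis of a benzyl aryl ether, both fast on Pd/C at 1 atm. The ketone is a vinylogous ester (donation from the C4 methoxyl, the C2 hydroxyl and the C4' hydroxyl) and is hydrogen-bonded to the C2 hydroxyl, so in neutral solvent it should be reduced far more slowly.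

## Compound list

1 | 3-methoxyphenol | COc1cccc(O)c1 | starting material
2 | 4-hydroxybenzoic acid | OC(=O)c1ccc(O)cc1 | starting material
3 | difluoroboron chelate of 4: 2,2-difluoro-4-(4-hydroxyphenyl)-7-methoxy-1,3,2-benzodioxaborinine, BF2 bridging the C2 phenolate oxygen and the ketone oxygen (zwitterionic O+–B− form) | COc1ccc2C(c3ccc(O)cc3)=[O+][B-](F)(F)Oc2c1 | intermediate
4 | (2-hydroxy-4-methoxyphenyl)(4-hydroxyphenyl)methanone | COc1ccc(C(=O)c2ccc(O)cc2)c(O)c1 | intermediate
5 | 4-(benzyloxy)benzaldehyde | O=Cc1ccc(OCc2ccccc2)cc1 | starting material
6 | triethyl phosphonoacetate | CCOC(=O)CP(=O)(OCC)OCC | starting material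
7 | ethyl (2E)-3-[4-(benzyloxy)phenyl]prop-2-enoate | CCOC(=O)/C=C/c1ccc(OCc2ccccc2)cc1 | intermediate
8 | (2E)-3-[4-(benzyloxy)phenyl]prop-2-en-1-ol | OC/C=C/c1ccc(OCc2ccccc2)cc1 | intermediate
9 | (5-{(2E)-3-[4-(benzyloxy)phenyl]prop-2-en-1-yl}-2-hydroxy-4-methoxyphenyl)(4-hydroxyphenyl)methanone | COc1cc(O)c(C(=O)c2ccc(O)cc2)cc1C/C=C/c1ccc(OCc2ccccc2)cc1 | intermediate
10 | {2-hydroxy-5-[3-(4-hydroxyphenyl)propyl]-4-methoxyphenyl}(4-hydroxyphenyl)methanone | COc1cc(O)c(C(=O)c2ccc(O)cc2)cc1CCCc1ccc(O)cc1 | target

## Step count and least certain steps

Total step count: 5. Longest linear sequence: 4 steps (steps 2, 3, 4 and 5, from 5 to 10).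

**Step 4 (key step).**
- **Risk:** the cinnamyl cation may be consumed by self-condensation of 8 (ether formation and oligomerisation through its own electron-rich styrene) faster than ring A captures it, because both donors of ring A are conjugated with the ketone. Loss of site selectivity towards C3 or ring B, and a second alkylation, are the secondary risks.
- **Fallback:** make the same C5–Cα bond by cross-coupling.
  - From 4, electrophilic iodination (N-iodosuccinimide, cat. CF3CO2H, MeCN, 0 °C) should go to C5 for the same electronic reasons, but irreversibly and with a small electrophile. It gives (2-hydroxy-5-iodo-4-methoxyphenyl)(4-hydroxyphenyl)methanone F1.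
  - Sonogashira coupling [Pd(PPh3)2Cl2, CuI, Et3N, DMF, 50 °C] with 1-(benzyloxy)-4-(prop-2-yn-1-yl)benzene F2 gives (5-{3-[4-(benzyloxy)phenyl]prop-1-yn-1-yl}-2-hydroxy-4-methoxyphenyl)(4-hydroxyphenyl)methanone F3. F2 is prepared from 4-(benzyloxy)benzyl chloride and ethynylmagnesium bromide with CuBr catalysis in THF.
  - Hydrogenation of F3 under the conditions of step 5 saturates the triple bond and removes the benzyl group. The fallback returns to the route at 10 and by-passes 9.
  - Base-induced isomerisation of the propargylic arene to an allene would be harmless, since both are reduced to the same propane chain.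

**Step 1.**
- **Risk:** acylation para to the hydroxyl of 1 (giving the 4-hydroxy-2-methoxy isomer), sluggish conversion because the 4-hydroxybenzoyl electrophile is a stabilised and therefore weak acylating species, and BF3-promoted loss of the methyl ether on prolonged heating.
- **Fallback:** fix the regiochemistry with a symmetrical arene and differentiate the oxygens afterwards.
  - From 1, O-methylation (MeI, K2CO3, acetone) gives 1,3-dimethoxybenzene F4, which can also be bought.
  - Friedel–Crafts acylation with 4-(benzyloxy)benzoic acid activated as its mixed trifluoroacetic anhydride [(CF3CO)2O, cat. H3PO4, rt] should occur only at C4 of F4 and give [4-(benzyloxy)phenyl](2,4-dimethoxyphenyl)methanone F5.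
  - BCl3 with pentamethylbenzene (CH2Cl2, −78 to 0 °C) then removes the benzyl ether and, through chelation to the ketone, only the ortho methyl ether. This returns to the route at 4.

**Step 5.**
- **Risk:** over-reduction, that is, hydrogenation of the diaryl ketone to the benzhydrol and hydrogenolysis onward to the diarylmethane once the alkene and the benzyl ether have reacted.
- **Fallback:** separate the two reductive events and use reagents that cannot attack a ketone.
  - From 9, diimide generated from 4-methylbenzenesulfonohydrazide and NaOAc (DME/H2O, reflux) saturates only the C=C bond and gives (5-{3-[4-(benzyloxy)phenyl]propyl}-2-hydroxy-4-methoxyphenyl)(4-hydroxyphenyl)methanone F6.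
  - BCl3 with pentamethylbenzene (CH2Cl2, −78 °C) cleaves the benzyl ether while the para methoxyl survives at that temperature. This returns to the route at 10.

## Further compounds

F1 | step 4 | (2-hydroxy-5-iodo-4-methoxyphenyl)(4-hydroxyphenyl)methanone | COc1cc(O)c(C(=O)c2ccc(O)cc2)cc1I
F2 | step 4 | 1-(benzyloxy)-4-(prop-2-yn-1-yl)benzene | C#CCc1ccc(OCc2ccccc2)cc1
F3 | step 4 | (5-{3-[4-(benzyloxy)phenyl]prop-1-yn-1-yl}-2-hydroxy-4-methoxyphenyl)(4-hydroxyphenyl)methanone | COc1cc(O)c(C(=O)c2ccc(O)cc2)cc1C#CCc1ccc(OCc2ccccc2)cc1
F4 | step 1 | 1,3-dimethoxybenzene | COc1cccc(OC)c1
F5 | step 1 | [4-(benzyloxy)phenyl](2,4-dimethoxyphenyl)methanone | COc1ccc(C(=O)c2ccc(OCc3ccccc3)cc2)c(OC)c1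
F6 | step 5 | (5-{3-[4-(benzyloxy)phenyl]propyl}-2-hydroxy-4-methoxyphenyl)(4-hydroxyphenyl)methanone | COc1cc(O)c(C(=O)c2ccc(O)cc2)cc1CCCc1ccc(OCc2ccccc2)cc1
A1 | alternative 1 | [4-(benzyloxy)phenyl](5-{3-[4-(benzyloxy)phenyl]propyl}-2,4-dihydroxyphenyl)methanone | Oc1cc(O)c(C(=O)c2ccc(OCc3ccccc3)cc2)cc1CCCc1ccc(OCc2ccccc2)cc1
A2 | alternative 1 | 1-[4-(benzyloxy)phenyl]butane-1,3-dione | CC(=O)CC(=O)c1ccc(OCc2ccccc2)cc1
A3 | alternative 1 | methyl 5-[4-(benzyloxy)phenyl]-2-(dimethoxymethyl)pentanoate (racemic) | COC(OC)C(CCCc1ccc(OCc2ccccc2)cc1)C(=O)OC
A4 | alternative 2 | methyl 5-(5-{3-[4-(benzyloxy)phenyl]propyl}-2-hydroxy-4-methoxybenzoyl)-2-hydroxybenzoate | COC(=O)c1cc(C(=O)c2cc(CCCc3ccc(OCc4ccccc4)cc3)c(OC)cc2O)ccc1O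
A5 | alternative 2 | 6-{3-[4-(benzyloxy)phenyl]propyl}-7-methoxy-4-oxo-4H-chromene-3-carbaldehyde | COc1cc2occ(C=O)c(=O)c2cc1CCCc1ccc(OCc2ccccc2)cc1
A6 | alternative 2 | 1-methoxy-1,3-bis(trimethylsilyloxy)buta-1,3-diene | COC(O[Si](C)(C)C)=CC(=C)O[Si](C)(C)C
A7 | alternative 2 | 1-(5-{3-[4-(benzyloxy)phenyl]propyl}-2-hydroxy-4-methoxyphenyl)ethan-1-one | COc1cc(O)c(C(C)=O)cc1CCCc1ccc(OCc2ccccc2)cc1
A8 | alternative 3 | [2-(benzyloxy)-5-{3-[4-(benzyloxy)phenyl]propyl}-4-methoxyphenyl][4-(benzyloxy)phenyl]methanone | COc1cc(OCc2ccccc2)c(C(=O)c2ccc(OCc3ccccc3)cc2)cc1CCCc1ccc(OCc2ccccc2)cc1
A9 | alternative 3 | 4-(benzyloxy)-5-[4-(benzyloxy)benzoyl]-2H-pyran-2-one | O=c1cc(OCc2ccccc2)c(C(=O)c2ccc(OCc3ccccc3)cc2)co1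
A10 | alternative 3 | 1-(benzyloxy)-4-(5-methoxypent-4-yn-1-yl)benzene | COC#CCCCc1ccc(OCc2ccccc2)cc1
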